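Numbering (eremophilane): ring A = C1–C2–C3–C4–C5–C10, ring B = C5–C6–C7–C8–C9–C10, C11 sits on C7. β is the face of the C4 and C5 methyl groups.
Cuts: the C3–O acyl bond (dienoic acid), the C1=C2 unsaturation (dehydrogenation), the C8=O/C7=C11 pair (oxidative transposition of a C11 carbinol made from a C7 ester), then C5–C6 and C7–C8 of ring B, and last C9–C10 (cross-coupling).
Enabling feature: ring B is a cyclohexene whose C9=C10 alkene lies between oxygenated C8 and quaternary C5, with the C11 branch on C7 next to C8. This is the retron of a 1-oxygenated diene C8=C9–C10=C5 carried by ring A plus an acrylate C6=C7–C11.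
Forward: ring A is bought as a cyclohexenone and taken to an enol triflate and then an E-ethoxydiene. The Diels–Alder reaction closes ring B. Ethanol loss, MeLi, acylation at C3 with the separately made acid, chromate transposition and dehydrogenation finish the molecule.
Stereochemistry: a lipase resolution fixes the C3 carbinol, anti cuprate addition relays it to C4, and a Mitsunobu inversion gives the 3,4-cis (3S) form. The pseudoaxial C4 methyl then steers the cycloaddition that sets C5. C6′ is bought with (S)-2-methylbutan-1-ol.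

Key step: step 9

Assumption: the lipase is taken to hydrolyse the (R)-acetate of 2 faster, as the empirical size rule for secondary alcohols predicts when the planar vinylogous-ester side counts as the large group; if the preference were opposite, the recovered acetate would be the (R)-series material.

Step 1
Reactants: 1 3-ethoxy-2-methylcyclohex-2-en-1-one
Product: 2 (±)-6-acetoxy-3-ethoxy-2-methylcyclohex-2-en-1-one
Conditions: Mn(OAc)3 (3 equiv), cyclohexane/AcOH 10:1, reflux
Reagents that add atoms: manganese triacetate, CC(=O)[O-].CC(=O)[O-].CC(=O)[O-].[Mn+3]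
Why: Mn(OAc)3-mediated α′-acetoxylation of an enone: the manganese enolate formed at C6, the only enolisable position next to the carbonyl, is oxidised and captured by acetate, giving the racemic acetate.

Step 2
Reactants: 2 (±)-6-acetoxy-3-ethoxy-2-methylcyclohex-2-en-1-one
Product: 3 (R)-3-ethoxy-6-hydroxy-2-methylcyclohex-2-en-1-one
Conditions: Burkholderia cepacia lipase, phosphate buffer pH 7/DMSO, rt, run to about half conversion
Reagents that add atoms: none
Why: Lipase-catalysed hydrolytic kinetic resolution, a known way to enantioenriched α′-oxygenated cyclic enones, should release the (R)-alcohol and leave the (S)-acetate, so that the carbinol centre (later C3) is obtained as one enantiomer after chromatographic separation.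

Step 3
Reactants: 3 (R)-3-ethoxy-6-hydroxy-2-methylcyclohex-2-en-1-one
Product: 4 (R)-6-(tert-butyldimethylsilyloxy)-3-ethoxy-2-methylcyclohex-2-en-1-one
Conditions: TBSCl, imidazole, DMF, rt
Reagents that add atoms: tert-butyldimethylsilyl chloride, CC(C)(C)[Si](C)(C)Cl
Why: Routine imidazole-promoted silylation of a secondary alcohol, which touches no stereocentre and installs the bulky group that will shield one enone face in step 5.

Step 4
Reactants: 4 (R)-6-(tert-butyldimethylsilyloxy)-3-ethoxy-2-methylcyclohex-2-en-1-one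
Product: 6 (R)-4-(tert-butyldimethylsilyloxy)-2-methylcyclohex-2-en-1-one, via ethoxy allylic alcohol 5 (not isolated)
Conditions: i-Bu2AlH, CH2Cl2, −78 °C; then 1 M HCl, THF, 0 °C
Reagents that add atoms: water, O
Why: Stork–Danheiser carbonyl transposition, in which 1,2-reduction of the vinylogous ester and acid hydrolysis of the resulting 3-ethoxy allylic alcohol shift the carbonyl to the former enol ether carbon while the silyloxy centre is untouched and becomes C4 of the new enone.

Step 5
Reactants: 6 (R)-4-(tert-butyldimethylsilyloxy)-2-methylcyclohex-2-en-1-one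
Product: 8 (3R,4R)-4-(tert-butyldimethylsilyloxy)-2,3-dimethylcyclohex-1-en-1-yl trifluoromethanesulfonate (3,4-trans), via lithium enolate 7 (not isolated)
Conditions: Me2CuLi (from MeLi, CuI), Et2O, −78 → −20 °C; then N-(5-chloropyridin-2-yl)bis(trifluoromethanesulfonimide), THF, −78 °C → rt
Reagents that add atoms: lithium dimethylcuprate, [Li+].C[Cu-]C; N-(5-chloropyridin-2-yl)bis(trifluoromethanesulfonimide), O=S(=O)(N(c1ccc(Cl)cn1)S(=O)(=O)C(F)(F)F)C(F)(F)F
Why: Gilman cuprate 1,4-addition to a 4-silyloxycyclohexenone takes place anti to the silyloxy group and so sets C4 (eremophilane numbering) trans to the C3 oxygen, and O-sulfonylation of the regiodefined enolate locks the tetrasubstituted C5=C10 double bond as the enol triflate.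

Step 6
Reactants: 8 (3R,4R)-4-(tert-butyldimethylsilyloxy)-2,3-dimethylcyclohex-1-en-1-yl trifluoromethanesulfonate
Product: 9 (3R,4R)-4-hydroxy-2,3-dimethylcyclohex-1-en-1-yl trifluoromethanesulfonate
Conditions: HF·pyridine, THF, 0 °C → rt
Reagents that add atoms: none
Why: Acidic fluoride desilylation removes the secondary TBS ether under conditions that enol triflates tolerate, in contrast to basic fluoride sources that can attack the sulfonate.

Step 7
Reactants: 9 (3R,4R)-4-hydroxy-2,3-dimethylcyclohex-1-en-1-yl trifluoromethanesulfonate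
Product: 10 (1S,2R)-2,3-dimethyl-4-(trifluoromethylsulfonyloxy)cyclohex-3-en-1-yl 4-nitrobenzoate (1,2-cis)
Conditions: 4-nitrobenzoic acid, PPh3, DIAD, toluene, 0 °C → rt
Reagents that add atoms: 4-nitrobenzoic acid, O=C(O)c1ccc(cc1)[N+](=O)[O-]
Why: Mitsunobu reaction, in which SN2 displacement of the oxyphosphonium ion by the carboxylate inverts C3 and gives the 3,4-cis (3S,4R) arrangement of the target, 4-nitrobenzoic acid being the standard partner for hindered secondary alcohols.

Step 8
Reactants: 10 (1S,2R)-2,3-dimethyl-4-(trifluoromethylsulfonyloxy)cyclohex-3-en-1-yl 4-nitrobenzoate; 11 (E)-2-ethoxyvinylboronic acid pinacol ester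
Product: 12 (1S,2R)-4-[(E)-2-ethoxyethenyl]-2,3-dimethylcyclohex-3-en-1-yl 4-nitrobenzoate
Conditions: PdCl2(dppf) (5 mol %), K3PO4, dioxane/H2O 20:1, 60 °C
Reagents that add atoms: none
Why: Suzuki–Miyaura coupling of an enol triflate and an alkenylboronate forms C9–C10 with retention of both alkene geometries, so the E enol ether that a Diels–Alder diene requires is delivered directly and no stereocentre is touched.

Step 9
Reactants: 12 (1S,2R)-4-[(E)-2-ethoxyethenyl]-2,3-dimethylcyclohex-3-en-1-yl 4-nitrobenzoate; 13 methyl acrylate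
Product: 14 methyl (3S,4R,5R,7R,8S)-8-ethoxy-3-(4-nitrobenzoyloxy)-12,13-dinoreremophil-9-en-11-oate (3β-ester, 4β,5β-dimethyl, 7α-CO2Me, 8α-OEt; endo adduct drawn)
Conditions: 13 (5 equiv), Et2AlCl (2.5 equiv), toluene/CH2Cl2, −78 → −20 °C
Reagents that add atoms: none
Why: The Et2AlCl-bound acrylate and the s-cis form of the 1-ethoxydiene C8=C9–C10=C5 combine in a normal-electron-demand, strongly asynchronous [4+2] cycloaddition in which C5–C6 runs ahead of C7–C8, and ring B closes as a six-membered carbocycle by intermolecular cycloaddition with the C9=C10 alkene left in place. The closest known reactions are the ortho-selective Diels–Alder additions of 1-alkoxy- and 1-silyloxydienes to acrylates and the Lewis-acid-promoted cycloadditions of 2-methyl-1-vinylcyclohexene-type dienes that create an angular methyl group. The required regioselectivity (acrylate CH2 to C5, ester-bearing carbon to C8) follows from the ethoxy donor, which puts the largest HOMO coefficient on C5 and is reinforced by the alkyl branch on C10. C5 is set by the C4 methyl, held pseudoaxial by A(1,2) strain against the C5 methyl with the C3 ester equatorial, so the dienophile should enter on the opposite (α) face and leave the C5 methyl cis to the C4 methyl. C8 follows suprafacially from the E enol ether (ethoxy α) and C7 from the endo preference of the bound ester, and since both centres are erased in step 10 their ratio is immaterial. The Lewis acid is needed because the methyl inside the diene at C5 penalises the s-cis conformer, and the low temperature keeps the 1,5-hydrogen shift of this diene type and acid cleavage of the enol ether out of play.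

Step 10
Reactants: 14 methyl (3S,4R,5R,7R,8S)-8-ethoxy-3-(4-nitrobenzoyloxy)-12,13-dinoreremophil-9-en-11-oate
Product: 16 methyl (3S,4R,5R)-3-hydroxy-12,13-dinoreremophila-7,9-dien-11-oate, via hydroxy ethoxy ester 15 (not isolated)
Conditions: NaOMe (0.3 equiv), MeOH, rt → 50 °C
Reagents that add atoms: none
Why: Catalytic methoxide first transesterifies the activated nitrobenzoate and then drives E1cB loss of the allylic β-ethoxy group from the C7 ester enolate (retro-oxa-Michael reaction), which funnels every C7/C8 isomer into one linearly conjugated dienoate.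

Step 11
Reactants: 16 methyl (3S,4R,5R)-3-hydroxy-12,13-dinoreremophila-7,9-dien-11-oate
Product: 18 (3S,4R,5R)-eremophila-7,9-diene-3,11-diol, via methyl ketone 17 (not isolated)
Conditions: MeLi (5 equiv), Et2O, −78 → 0 °C; then H2O
Reagents that add atoms: methyllithium, [Li]C
Why: Double 1,2-addition of methyllithium to the ester through the methyl ketone gives the dimethyl carbinol, a hard organolithium preferring the carbonyl carbon over the diene terminus, with one further equivalent consumed by the free C3 hydroxyl.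

Step 12
Reactants: 19 (S)-2-methylbutan-1-ol
Product: 20 (S)-2-methylbutanal
Conditions: TEMPO (1 mol %), KBr (10 mol %), NaOCl, NaHCO3, CH2Cl2/H2O, 0 °C
Reagents that add atoms: none
Why: TEMPO/hypochlorite (oxoammonium) oxidation of a primary alcohol stops at the aldehyde in the buffered two-phase system at 0 °C, conditions under which the α-stereocentre should not enolise.

Step 13
Reactants: 20 (S)-2-methylbutanal; 21 triethyl (E)-4-phosphonocrotonate
Product: 23 ethyl (2E,4E,6S)-6-methylocta-2,4-dienoate, via lithiated phosphonate 22 (not isolated)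
Conditions: 21, LiN(SiMe3)2, THF, −78 °C; then 20, −78 → 0 °C
Reagents that add atoms: none
Why: Vinylogous Horner–Wadsworth–Emmons olefination, in which the stabilised phosphonocrotonate anion gives the new C4′=C5′ alkene E and keeps the C2′=C3′ alkene E, the low temperature protecting the α-stereocentre of the aldehyde.

Step 14
Reactants: 23 ethyl (2E,4E,6S)-6-methylocta-2,4-dienoate
Product: 24 (2E,4E,6S)-6-methylocta-2,4-dienoic acid
Conditions: LiOH, THF/MeOH/H2O, rt; then 1 M HCl
Reagents that add atoms: lithium hydroxide, [Li+].[OH-]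
Why: Saponification of the ethyl ester by hydroxide followed by acidification, which affects neither the diene geometry nor the remote stereocentre.

Step 15
Reactants: 18 (3S,4R,5R)-eremophila-7,9-diene-3,11-diol; 24 (2E,4E,6S)-6-methylocta-2,4-dienoic acid
Product: 25 (3S,4R,5R)-11-hydroxyeremophila-7,9-dien-3-yl (2E,4E,6S)-6-methylocta-2,4-dienoate
Conditions: 24 (2 equiv), DIC, DMAP, CH2Cl2, 0 °C → rt
Reagents that add atoms: none
Why: Steglich esterification, in which the acylpyridinium ion acylates the secondary C3 hydroxyl with retention while the tertiary C11 hydroxyl is too hindered to compete.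

Step 16
Reactants: 25 (3S,4R,5R)-11-hydroxyeremophila-7,9-dien-3-yl (2E,4E,6S)-6-methylocta-2,4-dienoate
Product: 26 (3S,4R,5R)-8-oxoeremophila-7(11),9-dien-3-yl (2E,4E,6S)-6-methylocta-2,4-dienoate
Conditions: pyridinium chlorochromate [C5H5NH][CrO3Cl] (3 equiv), 4 Å molecular sieves, CH2Cl2, rt
Reagents that add atoms: pyridinium chlorochromate, [O-][Cr](=O)(=O)Cl.c1cc[nH+]cc1
Why: Babler–Dauben oxidative transposition, known for tertiary allylic and dienylic alcohols: the C11 chromate ester shifts by a [3,3] process to C8 with the alkene moving to C7=C11, and the secondary chromate then collapses irreversibly to the cross-conjugated dienone.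

Step 17
Reactants: 26 (3S,4R,5R)-8-oxoeremophila-7(11),9-dien-3-yl (2E,4E,6S)-6-methylocta-2,4-dienoate
Product: 27 (3S,4R,5R)-8-oxoeremophila-1,7(11),9-trien-3-yl (2E,4E,6S)-6-methylocta-2,4-dienoate (CNP0215744.1)
Conditions: chloranil (2 equiv), t-BuOH, reflux
Reagents that add atoms: none
Why: Quinone dehydrogenation of the kind that extends 4-en-3-ones and cross-conjugated dienones by a γ,δ double bond: the extended enol C8(OH)=C9–C10=C1 passes the axial C2 hydride to chloranil, no other site can be dehydrogenated because C7 bears no hydrogen and C5 is quaternary, and the stereocentres stay as they are.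

Compound list
1 | 3-ethoxy-2-methylcyclohex-2-en-1-one | CCOC1=C(C)C(=O)CCC1 | starting material
2 | (±)-6-acetoxy-3-ethoxy-2-methylcyclohex-2-en-1-one | CCOC1=C(C)C(=O)C(OC(C)=O)CC1 | intermediate
3 | (R)-3-ethoxy-6-hydroxy-2-methylcyclohex-2-en-1-one | CCOC1=C(C)C(=O)[C@H](O)CC1 | intermediate
4 | (R)-6-(tert-butyldimethylsilyloxy)-3-ethoxy-2-methylcyclohex-2-en-1-one | CCOC1=C(C)C(=O)[C@H](O[Si](C)(C)C(C)(C)C)CC1 | intermediate
5 | (6R)-6-(tert-butyldimethylsilyloxy)-3-ethoxy-2-methylcyclohex-2-en-1-ol (C1 epimers, not isolated) | CCOC1=C(C)C(O)[C@H](O[Si](C)(C)C(C)(C)C)CC1 | intermediate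
6 | (R)-4-(tert-butyldimethylsilyloxy)-2-methylcyclohex-2-en-1-one | CC1=C[C@H](O[Si](C)(C)C(C)(C)C)CCC1=O | intermediate
7 | lithium (3R,4R)-4-(tert-butyldimethylsilyloxy)-2,3-dimethylcyclohex-1-en-1-olate (not isolated) | [Li+].[O-]C1=C(C)[C@@H](C)[C@H](O[Si](C)(C)C(C)(C)C)CC1 | intermediate
8 | (3R,4R)-4-(tert-butyldimethylsilyloxy)-2,3-dimethylcyclohex-1-en-1-yl trifluoromethanesulfonate | O=S(=O)(OC1=C(C)[C@@H](C)[C@H](O[Si](C)(C)C(C)(C)C)CC1)C(F)(F)F | intermediate
9 | (3R,4R)-4-hydroxy-2,3-dimethylcyclohex-1-en-1-yl trifluoromethanesulfonate | O=S(=O)(OC1=C(C)[C@@H](C)[C@H](O)CC1)C(F)(F)F | intermediate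
10 | (1S,2R)-2,3-dimethyl-4-(trifluoromethylsulfonyloxy)cyclohex-3-en-1-yl 4-nitrobenzoate | O=S(=O)(OC1=C(C)[C@@H](C)[C@@H](OC(=O)c2ccc(cc2)[N+](=O)[O-])CC1)C(F)(F)F | intermediate
11 | (E)-2-ethoxyvinylboronic acid pinacol ester | CCO/C=C/B1OC(C)(C)C(C)(C)O1 | starting material
12 | (1S,2R)-4-[(E)-2-ethoxyethenyl]-2,3-dimethylcyclohex-3-en-1-yl 4-nitrobenzoate | CCO/C=C/C1=C(C)[C@@H](C)[C@@H](OC(=O)c2ccc(cc2)[N+](=O)[O-])CC1 | intermediate
13 | methyl acrylate | C=CC(=O)OC | starting material
14 | methyl (3S,4R,5R,7R,8S)-8-ethoxy-3-(4-nitrobenzoyloxy)-12,13-dinoreremophil-9-en-11-oate | COC(=O)[C@@H]1C[C@]2(C)[C@@H](C)[C@@H](OC(=O)c3ccc(cc3)[N+](=O)[O-])CCC2=C[C@@H]1OCC | intermediate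
15 | methyl (3S,4R,5R,7R,8S)-8-ethoxy-3-hydroxy-12,13-dinoreremophil-9-en-11-oate (not isolated) | COC(=O)[C@@H]1C[C@]2(C)[C@@H](C)[C@@H](O)CCC2=C[C@@H]1OCC | intermediate
16 | methyl (3S,4R,5R)-3-hydroxy-12,13-dinoreremophila-7,9-dien-11-oate | COC(=O)C1=CC=C2CC[C@H](O)[C@H](C)[C@@]2(C)C1 | intermediate
17 | (3S,4R,5R)-3-hydroxy-13-noreremophila-7,9-dien-11-one (present as its lithium alkoxide, not isolated) | CC(=O)C1=CC=C2CC[C@H](O)[C@H](C)[C@@]2(C)C1 | intermediate
18 | (3S,4R,5R)-eremophila-7,9-diene-3,11-diol | CC(C)(O)C1=CC=C2CC[C@H](O)[C@H](C)[C@@]2(C)C1 | intermediate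
19 | (S)-2-methylbutan-1-ol | CC[C@H](C)CO | starting material
20 | (S)-2-methylbutanal | CC[C@H](C)C=O | intermediate
21 | triethyl (E)-4-phosphonocrotonate | CCOC(=O)/C=C/CP(=O)(OCC)OCC | starting material
22 | lithiated triethyl 4-phosphonocrotonate (not isolated) | [Li+].CCOC(=O)/C=C/[CH-]P(=O)(OCC)OCC | intermediate
23 | ethyl (2E,4E,6S)-6-methylocta-2,4-dienoate | CC[C@H](C)/C=C/C=C/C(=O)OCC | intermediate
24 | (2E,4E,6S)-6-methylocta-2,4-dienoic acid | CC[C@H](C)/C=C/C=C/C(=O)O | intermediate
25 | (3S,4R,5R)-11-hydroxyeremophila-7,9-dien-3-yl (2E,4E,6S)-6-methylocta-2,4-dienoate | CC[C@H](C)/C=C/C=C/C(=O)O[C@H]1CCC2=CC=C(C(C)(C)O)C[C@]2(C)[C@H]1C | intermediate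
26 | (3S,4R,5R)-8-oxoeremophila-7(11),9-dien-3-yl (2E,4E,6S)-6-methylocta-2,4-dienoate | CC[C@H](C)/C=C/C=C/C(=O)O[C@H]1CCC2=CC(=O)C(=C(C)C)C[C@]2(C)[C@H]1C | intermediate
27 | (3S,4R,5R)-8-oxoeremophila-1,7(11),9-trien-3-yl (2E,4E,6S)-6-methylocta-2,4-dienoate (CNP0215744.1) | CC[C@H](C)/C=C/C=C/C(=O)O[C@H]1C=CC2=CC(=O)C(=C(C)C)C[C@]2(C)[C@H]1C | target

Total step count: 17. Longest linear sequence: 14 (steps 1–11 and 15–17).

Steps most likely to fail

Step 9. The cycloaddition may be too slow, since the C5 methyl lies inside the s-cis diene. Lewis-acid-induced breakdown of the enol ether, bond formation through C9 instead of C5, or loss of facial control may then take over. The fallback runs from 12 back to 16. The alkene dienophile is exchanged for an alkyne, the slim kind of dienophile that hindered 2-methyl-1-vinylcyclohexenes accept best. Heating 12 with methyl propiolate (toluene, 110 °C) should form the same C5–C6 and C7–C8 bonds and give the cyclohexa-1,4-diene ester methyl 8α-ethoxy-3β-(4-nitrobenzoyloxy)-12,13-dinoreremophila-6,9-dien-11-oate F1. Conjugate hydride delivery to C6 with [(Ph3P)CuH]6 (toluene, rt) generates the C7 enolate, which expels the C8 ethoxide and gives the nitrobenzoate dienoate methyl 3β-(4-nitrobenzoyloxy)-12,13-dinoreremophila-7,9-dien-11-oate F2. NaOMe in MeOH then frees the C3 hydroxyl and gives 16.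

Step 16. Ionisation of the tertiary dienylic carbinol and proton loss (dehydration) may outrun the [3,3] shift of the chromate ester. The fallback runs from 16 back to 26. Oxygen is put on C8 by conjugate borylation, and the isopropylidene is made by aldol-type dehydration.
- Copper-catalysed β-borylation of 16 (B2pin2, CuCl, DPEphos, NaOt-Bu, MeOH, THF, rt) should give the allylic boronate methyl 3β-hydroxy-8-(pinacolatoboryl)-12,13-dinoreremophil-9-en-11-oate F3.
- Oxidation with NaBO3·4H2O (THF/H2O) gives the dihydroxy ester methyl 3β,8-dihydroxy-12,13-dinoreremophil-9-en-11-oate F4.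
- Excess MeLi (Et2O, −78 → 0 °C) gives the triol eremophil-9-ene-3β,8,11-triol F5.
- MnO2 (CH2Cl2, rt) oxidises only the allylic C8 hydroxyl and gives the hydroxy enone 3β,11-dihydroxyeremophil-9-en-8-one F6.
- Acylation with 24 (DIC, DMAP) takes place at C3 and gives the ester 11-hydroxy-8-oxoeremophil-9-en-3β-yl (2E,4E,6S)-6-methylocta-2,4-dienoate F7.
- Catalytic p-TsOH in warm toluene dehydrates the β-hydroxy ketone to the conjugated isopropylidene of 26.

Step 17. Hydride abstraction from C2 is retarded by the neighbouring acyloxy group, and enolisation may run toward the isopropylidene methyls. Long heating also invites over-oxidation or loss of the allylic ester. The fallback runs from 26 to 27 and replaces hydride abstraction by a palladium enolate pathway. Soft enolisation (TBSOTf, Et3N, CH2Cl2, 0 °C) should give the extended silyl enol ether 8-(tert-butyldimethylsilyloxy)eremophila-1(10),7(11),8-trien-3β-yl (2E,4E,6S)-6-methylocta-2,4-dienoate F8. Saegusa–Ito oxidation with Pd(OAc)2 (MeCN/DMSO, rt) then places palladium at C1 and removes the C2 hydrogen by β-hydride elimination to give 27.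

Further compounds
F1 | step 9 | methyl 8α-ethoxy-3β-(4-nitrobenzoyloxy)-12,13-dinoreremophila-6,9-dien-11-oate | COC(=O)C1=C[C@]2(C)[C@@H](C)[C@@H](OC(=O)c3ccc(cc3)[N+](=O)[O-])CCC2=C[C@@H]1OCC
F2 | step 9 | methyl 3β-(4-nitrobenzoyloxy)-12,13-dinoreremophila-7,9-dien-11-oate | COC(=O)C1=CC=C2CC[C@H](OC(=O)c3ccc(cc3)[N+](=O)[O-])[C@H](C)[C@@]2(C)C1
F3 | step 16 | methyl 3β-hydroxy-8-(pinacolatoboryl)-12,13-dinoreremophil-9-en-11-oate (C7, C8 not defined) | COC(=O)C1C[C@]2(C)[C@@H](C)[C@@H](O)CCC2=CC1B3OC(C)(C)C(C)(C)O3
F4 | step 16 | methyl 3β,8-dihydroxy-12,13-dinoreremophil-9-en-11-oate (C7, C8 not defined) | COC(=O)C1C[C@]2(C)[C@@H](C)[C@@H](O)CCC2=CC1O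
F5 | step 16 | eremophil-9-ene-3β,8,11-triol (C7, C8 not defined) | CC(C)(O)C1C[C@]2(C)[C@@H](C)[C@@H](O)CCC2=CC1O
F6 | step 16 | 3β,11-dihydroxyeremophil-9-en-8-one (C7 not defined) | CC(C)(O)C1C[C@]2(C)[C@@H](C)[C@@H](O)CCC2=CC1=O
F7 | step 16 | 11-hydroxy-8-oxoeremophil-9-en-3β-yl (2E,4E,6S)-6-methylocta-2,4-dienoate (C7 not defined) | CC[C@H](C)/C=C/C=C/C(=O)O[C@H]1CCC2=CC(=O)C(C(C)(C)O)C[C@]2(C)[C@H]1C
F8 | step 17 | 8-(tert-butyldimethylsilyloxy)eremophila-1(10),7(11),8-trien-3β-yl (2E,4E,6S)-6-methylocta-2,4-dienoate | CC[C@H](C)/C=C/C=C/C(=O)O[C@H]1CC=C2C=C(O[Si](C)(C)C(C)(C)C)C(=C(C)C)C[C@]2(C)[C@H]1C
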